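## Structural features

Compound 34 is an ent-labdane; labdane numbering is used throughout (C1–C10 decalin, chain C11–C15 with methyl C16 on C13, C17 on C8, C18 and C19 on C4, C20 on C10). Ring A (C1–C5, C10) and ring B (C5–C10) are trans-fused. C8 carries the exocyclic methylene C17, C9 carries the C11–C15 acid chain, and C4 carries an axial methyl (C19) and an equatorial CH2O (C18) esterified with (E)-p-coumaric acid. Four contiguous stereocentres lie on the decalin (4S, 5S, 9R, 10S); the quaternary C4 and C10 flank C5–H. The C19 and C20 methyls are 1,3-diaxial on one face, H5 and H9 are axial on the other, and the C9 chain is equatorial and cis to C20. The fifth stereocentre, C13 (S), is remote and cannot be controlled from the rings. The fragile groups are the 8(17)-alkene (moves into the ring under strong acid), the cinnamate (ester and Michael acceptor, incompatible with organolithiums or with hydrolysis at C15), the oxidisable phenol and the free acid. The main difficulties are the C4/C5/C10 triad in the ent series, an exocyclic alkene next to the C9 stereocentre, and the independent C13 centre. The key step uses the fact that C5–H bears a carbon (C4) with one methyl and one oxygenated carbon, which is an opened methyloxirane and hence the isopropenyl group of carvone, and that ring B with its single one-carbon branch (C17 on C8) is the carvone ring, so only the C3–C4 bond is needed to close ring A.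

## Logic of the disconnections

34 is cut at the cinnamate C=C bond to 32 and 33. A decarboxylative condensation makes the (E)-alkene last, needs no phenol protection and tolerates the free C15 acid. The forward step only requires that 32 carry its malonyl group on O18.

32 is cut at the C18–O acyl bond to 30 and 31. C18–OH is the only hydroxyl in 30, and a carboxylic acid is not acylated by 31, so no protecting group is needed at C15.

30 goes back through 29 to 28 without skeletal change. The C15 acid is carried as an aldehyde acetal and C18–OH as a silyl ether, so one mild acid treatment frees both and one oxidation finishes C15. The acid must be too weak to move the 8(17)-alkene.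

28 is traced through 27 and 25 to 24: the C7–H bond, then the C7–O bond, then the oxirane. This exchanges the exocyclic alkene for the ring alkene that the carvone enone supplies. The forward steps must take a proton from C17 (not C9) and deliver hydride to C7 (not C17).

24 is cut at C9–H (back to 23) and at C9–C11 (back to 12 and 20). The whole chain arrives in one convergent addition to the C9 carbonyl. The forward steps demand addition anti to the C20 methyl and hydride delivery with inversion, which together place H9 anti to C20.

20 is traced through 19, 18, 16 and 14 to 13. The C13 stereocentre comes from desymmetrising a prochiral diester, and the two chain ends are then told apart by the order of reduction. The ester carbon must become C11 and the acid carbon C15.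

12 is traced through 10 and 9 to 8: the C3 carbonyl that the ring closure leaves is deleted, and O18 is silylated. The deoxygenation must distinguish the C3 ketone from the hindered C9 enone.

8 is cut at C3–C4 to 6 (key step). This removes ring A and the C4 stereocentre in one move and leaves a monocycle with every carvone carbon. The forward step needs a C4 radical that adds to a nitrile with the oxygenated carbon equatorial.

6 is traced through 5 to 3 and 4, and 3 to 1: the oxirane from the isopropenyl alkene, the C10–C1 bond by conjugate addition, the C10–C20 bond by enolate methylation. The second electrophile must enter trans to the isopropenyl group, which fixes C10 relative to C5.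

## Other disconnections considered

Alternative 1: The cut through C5–C10 and C8–C9 forms both rings at once from the open-chain triene A1, in which an (E,E)-1-silyloxydiene (C5–C8) is tethered through C1–C4 to an (E)-β-methyl enoate (C9=C10). Heat or a dialkylaluminium chloride would give cycloadduct A2 by intramolecular Diels–Alder reaction.
- In favour: one step makes rings A and B and the C5/C9/C10 triad, and the cis relation of C20 and C11 follows stereospecifically from the enoate geometry. The oxygen left on C8 is where a ketone for methylenation is wanted; on this point the alternative is better than the three-step alkene shift of steps 15–17.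
- Against: the only stereocentre in A1 is the quaternary C4, whose methyl and silyloxymethyl groups differ little in size, so facial control across the tether is expected to be weak. C4 must also be made enantiopure in an acyclic setting. The dienophile is β,β-disubstituted and the diene terminus adjoins a quaternary carbon. After A2 the C11 ester must still be extended by four carbons including C13.
- Comparison: the chosen plan takes absolute configuration from 1, sets C4 through a chair, and adds the full chain in one step (step 13). Both key steps are mechanistically well understood. Step count is probably equal up to the bicycle and higher for the alternative afterwards.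

Alternative 2: Ring A is taken from the resin acid A3, read so that its C4 (methyl, carboxyl) becomes C10 of the target and its C10 becomes C4. Ring B is closed between C8 and C9 by reductive coupling of the aldehyde and alkyne of A4 with a zerovalent nickel catalyst, a phosphine and a silane, giving the allylic silyl ether A5 with an exocyclic C9=C11 alkene.
- In favour: C4, C5 and C10 come fixed from the pool, so there is no diastereoselectivity question at C4; this is better than step 4. The key step attaches the whole chain with C13 in place while closing the ring, equal in convergence to step 13. The C8 oxygen is placed for oxidation and methylenation, again better than steps 15–17.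
- Against: degrading two rings of A3 to the differentiated arms of A4 (arene oxidation, carboxyl-to-alkyne homologation, telling two hindered carboxyls apart) needs far more steps than the four from 1 to 8. C9 would then depend on face-selective hydrogenation of a trisubstituted exocyclic alkene in the presence of a benzylic ether. Six-membered oxanickelacycle formation at a neopentyl alkyne is plausible but less usual than five-membered closure.
- Comparison: stronger in stereochemical certainty, weaker in step economy.

Alternative 3: The cut through C7–C8 and C9–C10 builds ring B by intermolecular Diels–Alder reaction of the ring A 2-silyloxydiene A6 with allenoate A7 under a chiral cationic oxazaborolidine Lewis acid, giving A8 with the C8 methylene, the C11 ester and the quaternary C10.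
- In favour: it is catalytic and enantioselective without a chiral pool, it is the shortest way to the bicycle, and the exocyclic alkene is present from the start; on these three points it is better than the chosen plan. Regiochemistry follows from the silyloxy group. C9 is epimerisable toward the desired equatorial orientation, equal in reliability to the hydride delivery of step 14.
- Against: the diene terminus C10 is fully substituted and next to quaternary C4, so reactivity and facial control are demanding. The symmetric 4,4-bis(oxymethyl) pattern means C4 is not yet a stereocentre, and one hydroxymethyl must later be reduced to methyl selectively. C5 must be set afterwards through the enol ether and a C6 deoxygenation. The β,γ-unsaturated ester of A8 can slip into conjugation, and the chain must be built stepwise with a separate answer for C13.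
- Comparison: fewer steps to ring B, more afterwards; overall comparable in length, with more open stereochemical questions than the chosen plan.

Key step: step 4

Remark on the chemistry (assumption): the esterase is taken to hydrolyse the pro-S ester of 13 to give the (R)-hemiester 14; if the other hemiester predominated, the chain ends would be differentiated in the reverse order (acid reduced first) to reach the same iodide 20.

## Route

Step 1
Reactants: 1 (S)-(+)-carvone
Product: 3 (5S)-2,6-dimethyl-5-(prop-1-en-2-yl)cyclohex-2-en-1-one (both C6 epimers), via lithium enolate 2 (not isolated)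
Conditions: LiN(i-Pr)2, THF, −78 °C; then MeI, −78 → 0 °C
Reagents that add atoms: iodomethane, CI; LiN(i-Pr)2, [Li]N(C(C)C)C(C)C (lithium of 2 only)
Why: Kinetic deprotonation at the only sp3 α-carbon (C6 of carvone) and C-methylation of the cross-conjugated enolate (enolate alkylation); the new centre forms as a mixture, which does not matter because it is made planar again in step 2.

Step 2
Reactants: 3 (5S)-2,6-dimethyl-5-(prop-1-en-2-yl)cyclohex-2-en-1-one; 4 acrylonitrile
Product: 5 3-[(1R,6R)-1,3-dimethyl-2-oxo-6-(prop-1-en-2-yl)cyclohex-3-en-1-yl]propanenitrile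
Conditions: KOt-Bu (cat.), t-BuOH/THF, 0 °C → rt
Reagents that add atoms: none
Why: Base-catalysed Michael addition of the C6 enolate; the acceptor should approach anti to the adjacent isopropenyl group, so the cyanoethyl chain ends trans to it and the quaternary centre (future C10) is set relative to C5, while the protic medium protonates the α-cyano carbanion before it can add back to the enone.

Step 3
Reactants: 5 3-[(1R,6R)-1,3-dimethyl-2-oxo-6-(prop-1-en-2-yl)cyclohex-3-en-1-yl]propanenitrile
Product: 6 3-[(1R,6S)-1,3-dimethyl-6-(2-methyloxiran-2-yl)-2-oxocyclohex-3-en-1-yl]propanenitrile (both oxirane epimers)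
Conditions: mCPBA, NaHCO3, CH2Cl2, 0 °C
Reagents that add atoms: 3-chloroperoxybenzoic acid, OOC(=O)c1cccc(Cl)c1
Why: Prilezhaev epoxidation; the electron-rich 1,1-disubstituted alkene should react much faster than the electron-poor enone alkene, and the configuration of the new oxirane carbon is irrelevant because it becomes a planar radical in step 4.

Step 4
Reactants: 6 3-[(1R,6S)-1,3-dimethyl-6-(2-methyloxiran-2-yl)-2-oxocyclohex-3-en-1-yl]propanenitrile
Product: 8 (4aS,5S,8aR)-5-(hydroxymethyl)-2,5,8a-trimethyl-4a,5,8,8a-tetrahydronaphthalene-1,6(4H,7H)-dione, via titanated ketimine 7 (not isolated)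
Conditions: Cp2TiCl2 (2.5 equiv), Zn dust, THF, rt, slow addition of 6; then 1 M HCl
Reagents that add atoms: water, O
Why: Cp2TiCl (trivalent titanium, made in the flask from Cp2TiCl2 and zinc) transfers one electron to the oxirane, which opens at its more substituted carbon to the tertiary C4 radical with O18 bound to titanium (Nugent–RajanBabu opening). The radical adds to the nitrile carbon C3 (6-exo-dig, forming C3–C4 and ring A); a second trivalent titanium traps the iminyl radical, and aqueous acid hydrolyses ketimine 7 to the C3 ketone. The closest known reaction type is the titanocene-mediated cyclisation of epoxy nitriles to β-hydroxy ketones. Ring A closes through a chair in which the tether on C10 and C4 on C5 are both equatorial on ring B, so the fusion is necessarily trans, as fixed in steps 1 and 2. The new stereocentre C4 is controlled by that chair: the bulky titanoxymethyl group should take the equatorial position and the methyl the axial one, syn to the C10 methyl. Both oxirane epimers give the same radical and converge. The step needs selectivity for the oxirane over the enone and for cyclisation over reduction or disproportionation of the radical; slow addition to excess reagent, the absence of a hydrogen donor, the hindered C9 carbonyl and the gem-dialkyl effect of C10 favour this.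

Step 5
Reactants: 8 (4aS,5S,8aR)-5-(hydroxymethyl)-2,5,8a-trimethyl-4a,5,8,8a-tetrahydronaphthalene-1,6(4H,7H)-dione
Product: 9 18-O-tert-butyldimethylsilyl ether of 8
Conditions: TBSCl, imidazole, DMF, rt
Reagents that add atoms: tert-butylchlorodimethylsilane, CC(C)(C)[Si](C)(C)Cl
Why: Silyl ether formation at the neopentyl primary alcohol; the non-basic conditions avoid retro-aldol loss of formaldehyde from the β-hydroxy ketone.

Step 6
Reactants: 9 18-O-tert-butyldimethylsilyl ether of 8
Product: 10 C3 (E)-N-tosylhydrazone of 9
Conditions: TsNHNH2, EtOH, AcOH (cat.), 60 °C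
Reagents that add atoms: 4-methylbenzenesulfonohydrazide, Cc1ccc(cc1)S(=O)(=O)NN
Why: Hydrazone condensation at the saturated C3 ketone; the C9 carbonyl is conjugated and flanked by quaternary C10 and substituted C8, so it should react far more slowly.

Step 7
Reactants: 10 C3 (E)-N-tosylhydrazone of 9
Product: 12 (4aR,5S,8aR)-5-{[tert-butyl(dimethyl)silyl]oxymethyl}-2,5,8a-trimethyl-4a,5,6,7,8,8a-hexahydronaphthalen-1(4H)-one, via N-boryl tosylhydrazine 11 (not isolated)
Conditions: catecholborane, CHCl3, 0 °C; then NaOAc·3H2O, reflux
Reagents that add atoms: catecholborane, B1Oc2ccccc2O1 (boron of 11 only)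
Why: Kabalka deoxygenation: hydride adds to the C=N bond, and acetate then triggers loss of sulfinate and dinitrogen to leave C3H2; the cyclic s-trans enone is not a substrate for conjugate reduction by catecholborane.

Step 8
Reactants: 13 dimethyl 3-methylpentanedioate
Product: 14 (R)-5-methoxy-3-methyl-5-oxopentanoic acid
Conditions: pig liver esterase, phosphate buffer pH 7/MeOH, −10 °C, NaOH (pH-stat); then HCl
Reagents that add atoms: water, O
Why: Enzymatic desymmetrisation of a prochiral diester creates the future C13 stereocentre; low temperature and methanol cosolvent are chosen because the enantioselectivity of this hydrolysis is known to depend on both.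

Step 9
Reactants: 14 (R)-5-methoxy-3-methyl-5-oxopentanoic acid
Product: 16 (4S)-4-methyloxan-2-one, via hydroxy acid 15 (not isolated)
Conditions: NaH, THF, 0 °C; then LiBH4, rt; then 2 M HCl
Reagents that add atoms: none
Why: The sodium carboxylate is inert to LiBH4, which reduces only the methyl ester (chemoselective ester reduction); acidification lactonises 15, so the former ester carbon becomes the O–CH2 carbon (future C11) and the carboxyl carbon stays as the future C15.

Step 10
Reactants: 16 (4S)-4-methyloxan-2-one
Product: 18 methyl (R)-5-iodo-3-methylpentanoate, via silyl ester 17 (not isolated)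
Conditions: TMSCl, NaI, MeCN, 60 °C; then MeOH, rt
Reagents that add atoms: sodium iodide, [Na+].[I-]; methanol, CO; chlorotrimethylsilane, C[Si](C)(C)Cl (silicon of 17 only)
Why: Iodotrimethylsilane made in the flask opens the lactone by SN2 attack of iodide at the O–CH2 carbon, and methanol with the silyl halide then esterifies the acid; the stereocentre is not touched.

Step 11
Reactants: 18 methyl (R)-5-iodo-3-methylpentanoate
Product: 19 (R)-5-iodo-3-methylpentanal
Conditions: i-Bu2AlH, CH2Cl2, −78 °C; then aq. KNaC4H4O6
Reagents that add atoms: none
Why: Partial ester reduction through the tetrahedral aluminium hemiacetal, which is stable at low temperature; a primary iodide is not reduced at −78 °C.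

Step 12
Reactants: 19 (R)-5-iodo-3-methylpentanal
Product: 20 (R)-5-iodo-1,1-dimethoxy-3-methylpentane
Conditions: HC(OMe)3, MeOH, PPTS (cat.), rt
Reagents that add atoms: trimethyl orthoformate, COC(OC)OC
Why: Acid-catalysed acetalisation with the orthoformate as water scavenger; the acetal holds C15 at the aldehyde level and tolerates the organolithium, palladium and amide-base steps ahead.

Step 13
Reactants: 20 (R)-5-iodo-1,1-dimethoxy-3-methylpentane; 12 (4aR,5S,8aR)-5-{[tert-butyl(dimethyl)silyl]oxymethyl}-2,5,8a-trimethyl-4a,5,6,7,8,8a-hexahydronaphthalen-1(4H)-one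
Product: 23 (13S)-18-[tert-butyl(dimethyl)silyloxy]-15,15-dimethoxy-9-(methoxycarbonyloxy)labd-7-ene with the ent configuration at C4, C5 and C10, C9–O syn and chain anti to the C20 methyl, via organolithium 21 (not isolated), via lithium alkoxide 22 (not isolated)
Conditions: 20, t-BuLi (2 equiv), Et2O/pentane, −78 °C; then 12, THF, −78 → 0 °C; then ClCO2Me, 0 °C → rt
Reagents that add atoms: methyl chloroformate, COC(=O)Cl; tert-butyllithium, [Li]C(C)(C)C (lithium of 21 and 22 only)
Why: Iodine–lithium exchange gives 21, which should add 1,2 to the C9 carbonyl from the face opposite the axial C20 methyl (there is no α′-hydrogen to enolise); the tertiary alkoxide 22 is acylated in the flask (alkoxide trapping as carbonate) because the hindered alcohol would be hard to acylate after isolation.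

Step 14
Reactants: 23 (13S)-18-[tert-butyl(dimethyl)silyloxy]-15,15-dimethoxy-9-(methoxycarbonyloxy)labd-7-ene
Product: 24 (13S)-18-[tert-butyl(dimethyl)silyloxy]-15,15-dimethoxy-ent-labd-7-ene
Conditions: Pd(OAc)2 (cat.), PBu3 (cat.), HCO2H, Et3N, THF, 40 °C
Reagents that add atoms: none
Why: Tsuji–Mandai hydrogenolysis of an allylic carbonate: zerovalent palladium ionises the carbonate with inversion, and the hydride formed by decarboxylation of the palladium formate is delivered on the palladium face to the more substituted allyl terminus C9, giving the less substituted C7=C8 alkene and C9–H anti to C20 (net inversion at C9).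

Step 15
Reactants: 24 (13S)-18-[tert-butyl(dimethyl)silyloxy]-15,15-dimethoxy-ent-labd-7-ene
Product: 25 7,8-epoxide of 24 (oxygen anti to the C20 methyl)
Conditions: mCPBA, NaHCO3, CH2Cl2, 0 °C
Reagents that add atoms: 3-chloroperoxybenzoic acid, OOC(=O)c1cccc(Cl)c1
Why: Prilezhaev epoxidation of the only alkene from the face away from the axial C20 methyl; either epimer would serve because C7 and C8 lose their configuration in step 17.

Step 16
Reactants: 25 7,8-epoxide of 24
Product: 27 (13S)-18-[tert-butyl(dimethyl)silyloxy]-15,15-dimethoxy-ent-labd-8(17)-en-7-yl methyl carbonate (C7–O anti to the C20 methyl), via lithium alkoxide 26 (not isolated)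
Conditions: Et2NH, n-BuLi, Et2O/hexane, 0 °C → reflux; then ClCO2Me, 0 °C → rt
Reagents that add atoms: methyl chloroformate, COC(=O)Cl; butyllithium, [Li]CCCC (lithium of 26 only)
Why: Lithium dialkylamide isomerisation of a 1-methylcyclohexene oxide by syn-elimination, which should take a proton from the unhindered C17 methyl and not the tertiary C9–H, giving the exocyclic allylic alkoxide 26; this is trapped as its carbonate in the same flask.

Step 17
Reactants: 27 (13S)-18-[tert-butyl(dimethyl)silyloxy]-15,15-dimethoxy-ent-labd-8(17)-en-7-yl methyl carbonate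
Product: 28 (13S)-18-[tert-butyl(dimethyl)silyloxy]-15,15-dimethoxy-ent-labd-8(17)-ene
Conditions: Pd(OAc)2 (cat.), PBu3 (cat.), HCO2H, Et3N, THF, 40 °C
Reagents that add atoms: none
Why: Second Tsuji–Mandai hydrogenolysis: the allylpalladium formate has termini C7 (secondary) and C17 (primary), and with PBu3 hydride goes to the more substituted terminus C7, which keeps the alkene exocyclic.

Step 18
Reactants: 28 (13S)-18-[tert-butyl(dimethyl)silyloxy]-15,15-dimethoxy-ent-labd-8(17)-ene
Product: 29 (13S)-18-hydroxy-ent-labd-8(17)-en-15-al
Conditions: HF (48% aq.), MeCN, 0 °C → rt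
Reagents that add atoms: water, O
Why: Aqueous hydrogen fluoride cleaves the silyl ether and hydrolyses the dimethyl acetal in one operation (acidic deprotection) and is too weak an acid to protonate the 1,1-disubstituted alkene.

Step 19
Reactants: 29 (13S)-18-hydroxy-ent-labd-8(17)-en-15-al
Product: 30 (13S)-18-hydroxy-ent-labd-8(17)-en-15-oic acid
Conditions: NaClO2, NaH2PO4, 2-methylbut-2-ene, t-BuOH/H2O, rt
Reagents that add atoms: sodium chlorite, [Na+].[O-]Cl=O
Why: Pinnick oxidation converts the aldehyde to the acid without touching the primary alcohol; the scavenger alkene removes hypochlorous acid before it can attack the exocyclic alkene.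

Step 20
Reactants: 30 (13S)-18-hydroxy-ent-labd-8(17)-en-15-oic acid; 31 2,2-dimethyl-1,3-dioxane-4,6-dione (Meldrum's acid)
Product: 32 (13S)-18-(carboxyacetoxy)-ent-labd-8(17)-en-15-oic acid
Conditions: toluene, 100 °C
Reagents that add atoms: none
Why: Alcoholysis of Meldrum's acid: the only hydroxyl (C18) opens the dioxanedione with loss of acetone to give the malonic half-ester; the C15 acid is not an acyl acceptor under these conditions.

Step 21
Reactants: 32 (13S)-18-(carboxyacetoxy)-ent-labd-8(17)-en-15-oic acid; 33 4-hydroxybenzaldehyde
Product: 34 (3S)-5-[(1R,4aS,5S,8aS)-5-({[(2E)-3-(4-hydroxyphenyl)prop-2-enoyl]oxy}methyl)-5,8a-dimethyl-2-methylidenedecahydronaphthalen-1-yl]-3-methylpentanoic acid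
Conditions: pyridine, piperidine (cat.), 90 °C
Reagents that add atoms: none
Why: Knoevenagel condensation in the Doebner modification: amine-catalysed condensation of the malonic half-ester with the aldehyde and decarboxylative elimination give the (E)-cinnamate directly with the phenol free; the C15 carboxylate, the alkene and all five stereocentres are spectators.

## Compound list

1 | (S)-(+)-carvone, (5S)-2-methyl-5-(prop-1-en-2-yl)cyclohex-2-en-1-one | CC1=CC[C@H](C(C)=C)CC1=O | starting material
2 | lithium dienolate of 1 (O–Li on C1, C1=C6) | CC1=CC[C@H](C(C)=C)C=C1O[Li] | intermediate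
3 | (5S)-2,6-dimethyl-5-(prop-1-en-2-yl)cyclohex-2-en-1-one (both C6 epimers) | CC1=CC[C@H](C(C)=C)C(C)C1=O | intermediate
4 | acrylonitrile | C=CC#N | starting material
5 | 3-[(1R,6R)-1,3-dimethyl-2-oxo-6-(prop-1-en-2-yl)cyclohex-3-en-1-yl]propanenitrile | CC1=CC[C@H](C(C)=C)[C@@](C)(CCC#N)C1=O | intermediate
6 | 3-[(1R,6S)-1,3-dimethyl-6-(2-methyloxiran-2-yl)-2-oxocyclohex-3-en-1-yl]propanenitrile (both oxirane epimers) | CC1=CC[C@H](C2(C)CO2)[C@@](C)(CCC#N)C1=O | intermediate
7 | C3 ketimine corresponding to 8, bound to titanium at N and O18 in the flask (drawn as the free hydroxy imine) | CC1=CC[C@@H]2[C@@](C)(CO)C(=N)CC[C@@]2(C)C1=O | intermediate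
8 | (4aS,5S,8aR)-5-(hydroxymethyl)-2,5,8a-trimethyl-4a,5,8,8a-tetrahydronaphthalene-1,6(4H,7H)-dione (18-hydroxy-3,9-dione, C7=C8 enone) | CC1=CC[C@@H]2[C@@](C)(CO)C(=O)CC[C@@]2(C)C1=O | intermediate
9 | 18-O-tert-butyldimethylsilyl ether of 8 | CC1=CC[C@@H]2[C@@](C)(CO[Si](C)(C)C(C)(C)C)C(=O)CC[C@@]2(C)C1=O | intermediate
10 | C3 (E)-N-tosylhydrazone of 9 | CC1=CC[C@@H]2[C@@](C)(CO[Si](C)(C)C(C)(C)C)/C(=N/NS(=O)(=O)c3ccc(C)cc3)CC[C@@]2(C)C1=O | intermediate
11 | N-(1,3,2-benzodioxaborol-2-yl)-N′-tosylhydrazine formed from 10 (C3–H, C3 epimers) | CC1=CC[C@@H]2[C@@](C)(CO[Si](C)(C)C(C)(C)C)C(N(NS(=O)(=O)c3ccc(C)cc3)B3Oc4ccccc4O3)CC[C@@]2(C)C1=O | intermediate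
12 | (4aR,5S,8aR)-5-{[tert-butyl(dimethyl)silyl]oxymethyl}-2,5,8a-trimethyl-4a,5,6,7,8,8a-hexahydronaphthalen-1(4H)-one | CC1=CC[C@@H]2[C@@](C)(CO[Si](C)(C)C(C)(C)C)CCC[C@@]2(C)C1=O | intermediate
13 | dimethyl 3-methylpentanedioate | COC(=O)CC(C)CC(=O)OC | starting material
14 | (R)-5-methoxy-3-methyl-5-oxopentanoic acid | COC(=O)C[C@H](C)CC(=O)O | intermediate
15 | (S)-5-hydroxy-3-methylpentanoic acid (carboxylate in the flask) | OCC[C@H](C)CC(=O)O | intermediate
16 | (4S)-4-methyloxan-2-one | C[C@H]1CCOC(=O)C1 | intermediate
17 | trimethylsilyl (R)-5-iodo-3-methylpentanoate | ICC[C@H](C)CC(=O)O[Si](C)(C)C | intermediate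
18 | methyl (R)-5-iodo-3-methylpentanoate | ICC[C@H](C)CC(=O)OC | intermediate
19 | (R)-5-iodo-3-methylpentanal | ICC[C@H](C)CC=O | intermediate
20 | (R)-5-iodo-1,1-dimethoxy-3-methylpentane | ICC[C@H](C)CC(OC)OC | intermediate
21 | [(3S)-5,5-dimethoxy-3-methylpentyl]lithium | [Li]CC[C@H](C)CC(OC)OC | intermediate
22 | lithium C9 alkoxide from 12 and 21 (O syn, chain anti to the C20 methyl) | CC1=CC[C@@H]2[C@@](C)(CO[Si](C)(C)C(C)(C)C)CCC[C@@]2(C)[C@@]1(O[Li])CC[C@H](C)CC(OC)OC | intermediate
23 | (13S)-18-[tert-butyl(dimethyl)silyloxy]-15,15-dimethoxy-9-(methoxycarbonyloxy)labd-7-ene, ent configuration at C4, C5, C10, C9–O syn to the C20 methyl | CC1=CC[C@@H]2[C@@](C)(CO[Si](C)(C)C(C)(C)C)CCC[C@@]2(C)[C@@]1(OC(=O)OC)CC[C@H](C)CC(OC)OC | intermediate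
24 | (13S)-18-[tert-butyl(dimethyl)silyloxy]-15,15-dimethoxy-ent-labd-7-ene | CC1=CC[C@@H]2[C@@](C)(CO[Si](C)(C)C(C)(C)C)CCC[C@@]2(C)[C@@H]1CC[C@H](C)CC(OC)OC | intermediate
25 | 7,8-epoxide of 24, oxygen anti to the C20 methyl | C[C@]12O[C@H]1C[C@@H]3[C@@](C)(CO[Si](C)(C)C(C)(C)C)CCC[C@@]3(C)[C@@H]2CC[C@H](C)CC(OC)OC | intermediate
26 | lithium C7 alkoxide of the 8(17)-en-7-ol from 25 | C=C1[C@@H](O[Li])C[C@@H]2[C@@](C)(CO[Si](C)(C)C(C)(C)C)CCC[C@@]2(C)[C@@H]1CC[C@H](C)CC(OC)OC | intermediate
27 | (13S)-18-[tert-butyl(dimethyl)silyloxy]-15,15-dimethoxy-ent-labd-8(17)-en-7-yl methyl carbonate (C7–O anti to the C20 methyl) | C=C1[C@@H](OC(=O)OC)C[C@@H]2[C@@](C)(CO[Si](C)(C)C(C)(C)C)CCC[C@@]2(C)[C@@H]1CC[C@H](C)CC(OC)OC | intermediate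
28 | (13S)-18-[tert-butyl(dimethyl)silyloxy]-15,15-dimethoxy-ent-labd-8(17)-ene | C=C1CC[C@@H]2[C@@](C)(CO[Si](C)(C)C(C)(C)C)CCC[C@@]2(C)[C@@H]1CC[C@H](C)CC(OC)OC | intermediate
29 | (13S)-18-hydroxy-ent-labd-8(17)-en-15-al | C=C1CC[C@@H]2[C@@](C)(CO)CCC[C@@]2(C)[C@@H]1CC[C@H](C)CC=O | intermediate
30 | (13S)-18-hydroxy-ent-labd-8(17)-en-15-oic acid | C=C1CC[C@@H]2[C@@](C)(CO)CCC[C@@]2(C)[C@@H]1CC[C@H](C)CC(=O)O | intermediate
31 | 2,2-dimethyl-1,3-dioxane-4,6-dione (Meldrum's acid) | CC1(C)OC(=O)CC(=O)O1 | starting material
32 | (13S)-18-(carboxyacetoxy)-ent-labd-8(17)-en-15-oic acid | C=C1CC[C@@H]2[C@@](C)(COC(=O)CC(=O)O)CCC[C@@]2(C)[C@@H]1CC[C@H](C)CC(=O)O | intermediate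
33 | 4-hydroxybenzaldehyde | O=Cc1ccc(O)cc1 | starting material
34 | (13S)-18-[(E)-4-hydroxycinnamoyloxy]-ent-labd-8(17)-en-15-oic acid; (3S)-5-[(1R,4aS,5S,8aS)-5-({[(2E)-3-(4-hydroxyphenyl)prop-2-enoyl]oxy}methyl)-5,8a-dimethyl-2-methylidenedecahydronaphthalen-1-yl]-3-methylpentanoic acid | C=C1CC[C@@H]2[C@@](C)(COC(=O)/C=C/c3ccc(O)cc3)CCC[C@@]2(C)[C@@H]1CC[C@H](C)CC(=O)O | target

## Step count and least certain steps

Total: 21 steps. Longest linear sequence: 16 steps (steps 1–7 and 13–21, from 1); the chain branch (steps 8–12) joins at step 13.

**Step 4 (key step).** The most likely failure is single-electron reduction of the enone by trivalent titanium (ketyl formation, reductive dimerisation), or reduction or disproportionation of the tertiary radical before it reaches the nitrile; weak discrimination between the two chair orientations at C4 is also possible. Fallback, setting out from 6 and returning at 8: the C9 carbonyl is reduced 1,2 with NaBH4/CeCl3·7H2O to the epoxy allylic alcohol F1, which no longer has an electron-poor alkene. The same Cp2TiCl cyclisation and acid work-up then give the keto diol F2, and MnO2 oxidises only the allylic C9 alcohol to give 8.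

**Step 14 (with the carbonate made in step 13).** Possible failures are incomplete acylation of the hindered tertiary alkoxide, β-hydride elimination of the allylpalladium species to dienes, hydride transfer to C7 instead of C9, or loss of facial fidelity at C9 if the addition in step 13 is not face-selective. Fallback, setting out from 12 (with 21 made as in step 13) and returning at 24: the addition is quenched with water to give the tertiary allylic alcohol F3. Oxidative 1,3-transposition with pyridinium chlorochromate, C5H5NH[CrO3Cl] (Dauben oxidation, NaOAc buffer), gives the 7-oxo-8-ene F4. Li/NH3 reduction sets C9–H by axial protonation whatever the configuration of F3, and the enolate is trapped with PhNTf2 as the enol triflate F5. Reduction with Pd(OAc)2, PPh3, Bu3N and HCO2H then gives 24.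

**Step 17.** The risk is poor regioselectivity of hydride transfer: delivery to the primary terminus C17 returns 24, which could be recycled but lowers throughput. Fallback, setting out from 25 and returning at 28: the amide-base opening of step 16 is worked up with water to give the allylic alcohol F6. Ph3SiOReO3-catalysed 1,3-transposition moves the hydroxyl to C17 and the alkene to C7=C8, giving the primary allylic alcohol F7. Mitsunobu displacement with 2-nitrobenzenesulfonylhydrazide (PPh3, diethyl azodicarboxylate) and warming lets the allylic diazene lose dinitrogen by a retro-ene shift that delivers hydrogen to C7 and places the alkene at C8(17) by mechanism.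

**Step 7 (with step 6).** The risk is loss of chemoselectivity between the two carbonyls: slow hydrazone formation at the neopentyl C3 ketone and competing reduction at C9. Fallback, setting out from 9 and returning at 12: NaBH4 at low temperature reduces the saturated C3 ketone in preference to the hindered enone, giving the C3 alcohol F8. 1,1′-Thiocarbonyldiimidazole gives the imidazolylthiocarbonate F9 without base, so the silyl group cannot migrate from O18 to O3. Bu3SnH with azobisisobutyronitrile then removes the oxygen (Barton–McCombie deoxygenation).

## Further compounds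

F1 | step 4 | 3-[(1R,6S)-2-hydroxy-1,3-dimethyl-6-(2-methyloxiran-2-yl)cyclohex-3-en-1-yl]propanenitrile (carbinol and oxirane epimers) | CC1=CC[C@H](C2(C)CO2)[C@@](C)(CCC#N)C1O
F2 | step 4 | 9,18-dihydroxy analogue of 8 (C9 carbinol in place of the C9 ketone, C3 ketone kept) | CC1=CC[C@@H]2[C@@](C)(CO)C(=O)CC[C@@]2(C)C1O
F3 | step 14 | tertiary C9 alcohol corresponding to 23 | CC1=CC[C@@H]2[C@@](C)(CO[Si](C)(C)C(C)(C)C)CCC[C@@]2(C)[C@@]1(O)CC[C@H](C)CC(OC)OC
F4 | step 14 | (13S)-18-[tert-butyl(dimethyl)silyloxy]-15,15-dimethoxy-ent-labd-8-en-7-one | O=C1C[C@@H]2[C@@](C)(CO[Si](C)(C)C(C)(C)C)CCC[C@@]2(C)C(CC[C@H](C)CC(OC)OC)=C1C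
F5 | step 14 | (13S)-18-[tert-butyl(dimethyl)silyloxy]-15,15-dimethoxy-ent-labd-7-en-7-yl trifluoromethanesulfonate | CC1=C(OS(=O)(=O)C(F)(F)F)C[C@@H]2[C@@](C)(CO[Si](C)(C)C(C)(C)C)CCC[C@@]2(C)[C@@H]1CC[C@H](C)CC(OC)OC
F6 | step 17 | (13S)-18-[tert-butyl(dimethyl)silyloxy]-15,15-dimethoxy-ent-labd-8(17)-en-7-ol (C7–O anti to the C20 methyl) | C=C1[C@@H](O)C[C@@H]2[C@@](C)(CO[Si](C)(C)C(C)(C)C)CCC[C@@]2(C)[C@@H]1CC[C@H](C)CC(OC)OC
F7 | step 17 | (13S)-18-[tert-butyl(dimethyl)silyloxy]-15,15-dimethoxy-ent-labd-7-en-17-ol | OCC1=CC[C@@H]2[C@@](C)(CO[Si](C)(C)C(C)(C)C)CCC[C@@]2(C)[C@@H]1CC[C@H](C)CC(OC)OC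
F8 | step 7 | C3 alcohol from 9 (C3 epimers, C9 enone kept) | CC1=CC[C@@H]2[C@@](C)(CO[Si](C)(C)C(C)(C)C)C(O)CC[C@@]2(C)C1=O
F9 | step 7 | O-(imidazol-1-ylthiocarbonyl) derivative of F8 | CC1=CC[C@@H]2[C@@](C)(CO[Si](C)(C)C(C)(C)C)C(OC(=S)n3ccnc3)CC[C@@]2(C)C1=O
A1 | alternative 1 | open-chain silyloxytriene enoate, precursor of the intramolecular cycloaddition | COC(=O)/C=C(\C)CCC[C@](C)(CO[Si](c1ccccc1)(c1ccccc1)C(C)(C)C)/C=C/C=C/O[Si](C)(C)C(C)(C)C
A2 | alternative 1 | trans-fused cycloadduct with C8 silyl ether, C6=C7 alkene and C11 methyl ester | CC(C)(C)[Si](C)(C)O[C@@H]1C=C[C@@H]2[C@@](C)(CO[Si](c3ccccc3)(c3ccccc3)C(C)(C)C)CCC[C@@]2(C)[C@@H]1C(=O)OC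
A3 | alternative 2 | dehydroabietic acid | CC(C)C1=CC2=C(C=C1)[C@]3(CCC[C@@]([C@@H]3CC2)(C)C(=O)O)C
A4 | alternative 2 | ring A ynal with the C6–C8 aldehyde arm on C5 and the C9≡C11 alkyne chain on C10 | O=CCC[C@@H]1[C@@](C)(COCc2ccc(OC)cc2)CCC[C@@]1(C)C#CC[C@H](C)CCO[Si](c1ccccc1)(c1ccccc1)C(C)(C)C
A5 | alternative 2 | ring B allylic triethylsilyl ether with exocyclic C9=C11 alkene (C8 as one epimer) | CC[Si](CC)(CC)O[C@@H]1CC[C@@H]2[C@@](C)(COCc3ccc(OC)cc3)CCC[C@@]2(C)/C1=C\C[C@H](C)CCO[Si](c1ccccc1)(c1ccccc1)C(C)(C)C
A6 | alternative 3 | ring A 2-silyloxydiene with the spiro acetonide at C4 | C=C(O[Si](C)(C)C(C)(C)C)C1=C(C)CCCC12COC(C)(C)OC2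
A7 | alternative 3 | ethyl buta-2,3-dienoate | C=C=CC(=O)OCC
A8 | alternative 3 | cycloadduct with C5=C6 silyl enol ether, C8 methylene and C11 ethyl ester | C=C1CC(O[Si](C)(C)C(C)(C)C)=C2C3(COC(C)(C)OC3)CCC[C@@]2(C)[C@@H]1C(=O)OCC
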